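All constants are made up, and the outcome is calculated.

If every bit of starting material has to end as product, the question for these flasks is how much of it outlasts the chain.

    initiator → 2 initiating radical (k1 = 0.016 /s)
    starting material + initiating radical → capped initiator + first chain carrier (k2 = 4.1 × 10⁵ /M/s)
    partner + first chain carrier ⇌ product + second chain carrier (K3 = 7.3, k3 = 35000 /M/s)
    starting material + second chain carrier → by-product + first chain carrier (k4 = 12000 /M/s)
    2 second chain carrier → ended chains (k5 = 4 × 10⁶ /M/s)
    partner → decomposed reagent (k6 = 0.013 /s)

| flask | starting material | partner | initiator | time | remark |
|---|---|---|---|---|---|
| teal | 15 mM (fed, over 1.50 min) | 15.8 mM | 1.5 mM | 1.5 min | a stirred flask in which starting material is dosed at a steady rate over 1.50 min without added volume, worked up at 1.5 min |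
| ochre | 15 mM | 15.8 mM (fed, over 1.50 min) | 1.5 mM | 1.5 min | a stirred flask in which partner is dosed at a steady rate over 1.50 min without added volume, worked up at 1.5 min |
| green | 15 mM | 15.8 mM | 1.5 mM | 1.5 min | everything together in a closed stirred flask, run for 1.5 min |
| violet | 15 mM | 15.8 mM | 1.5 mM |  | a single well-mixed tank run continuously and read at steady state, 1.5 min in it on average |

- a doubled species enters its step squared and goes two at a time
- the stated concentrations are those of everything mixed, before any reaction; amounts are the same in each set-up
- the feed brings no volume worth counting
- run time (teal): 1.5 min

1. the set-up with the highest amount of product at the outlet or at the end, in percent of the starting material put in ("none" if the first two lie within 2 percentage points) (teal / ochre / green / violet / none)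
2. amount of product at the outlet or at the end, in percent of the starting material put in, teal
3. amount of product at the outlet or at the end, in percent of the starting material put in, ochre
4. amount of product at the outlet or at the end, in percent of the starting material put in, green
5. amount of product at the outlet or at the end, in percent of the starting material put in, violet

I reckon the ochre flask by hand, replacing falling curves by their means. The initiator's mean level over the run is N = 0.795 mM, and at two radicals per initiator lost it supplies R = 0.0254 mM/s. If termination keeps up with supply, the level Y of second chain carrier is the square root of the initiator's decay constant times N over the termination constant, 0.00178 mM. At that level a second chain carrier has a half-life by termination of 0.0701 s, far shorter than the run, so I keep that balance.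

The chain clock is κ = 0.0214 /s, the mean pseudo-first-order rate at which second chain carrier consumes starting material. Each radical supplied also takes one starting material when it starts a chain. Assuming the fed partner keeps pace, a charge c leaves (c + R/κ)e^(−κt) − R/κ, which in ochre is 1.17 mM, or 7.81% of the charge. So I expect 92.2% product. The mean costs little: κt is 1.93, and integrating the falling carrier level gives 1.89.

The forecast says 53% for teal, 87% for ochre, 80% for green and 67% for violet, with ochre best, holding that “feeding it (ochre) protects it from decay and starves termination while carriers build up”. My ochre figure stands above its own.

The simulation gives 54.2%, 89.0%, 79.8% and 67.2% in that order, so ochre is best, as forecast. That place would be lost if partner decay were taken away, with green then at 91.0%.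

Ochre keeps 10.9% of its starting material against my 7.81%. Part of what leaves it there is the falling initiator: with the initiator held level, ochre's yield reaches 99.6%. The clock contains no starting material, so I carry κ and R unchanged to the neighbour of ochre charged with 6.0 mM. There the remainder comes out at −0.141 mM, below zero, so the charge should be consumed before work-up. That flask ends with 0.028% of its starting material.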